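## Structural features

The target is a sesquilignan with six rings. A 4-hydroxy-3-methoxyphenyl ring (ring A) sits on C2 of a 2,3-dihydrobenzofuran (benzo ring B, dihydrofuran ring C). C5 of ring B carries a cis-fused 3,7-dioxabicyclo[3.3.0]octane (rings D and E, atoms C1′, C2′, O3′, C4′, C5′, C6′, O7′, C8′), which ends in a 4-hydroxy-3,5-dimethoxyphenyl ring (ring F) on C6′.

Ring B is a 1,2,3,5-tetrasubstituted benzene. C3a and C7a are the fusion atoms, C7a bears the ring oxygen O1, the adjacent C7 bears OMe, C5 bears the bicycle, and C4 and C6 bear hydrogen.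

There are two stereochemical clusters. C2 and C3 are adjacent and both S, so aryl and CH2OH lie on the same face (cis, the less stable arrangement). C1′, C2′, C5′ and C6′ are contiguous, (1′R,2′S,5′R,6′S), with both aryl groups exo. Ring B separates the clusters, so neither can direct the other.

Three benzylic C–O bonds are fragile. C2–O1 has an aryloxide leaving group and a para-oxygenated aryl group, so acid can open it and reclose it to the trans isomer. C2′–O3′ and C6′–O7′ are open to acid epimerisation and to hydrogenolysis. The free phenols are sensitive to oxidation and, under base, to quinone methide formation.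

The real difficulty is threefold: the contra-thermodynamic cis C2/C3 pair, the vicinal oxygens on C7/C7a of ring B, and absolute control of four further centres remote from the first two.

The key step uses the O1-on-C7a / oxygen-on-C7 pattern together with the C3a–C7a fusion. A furan supplies C3a, C4, C5, C6 and the future C7 oxygen; an ethynyl ether on the C2 oxygen supplies C7a and C7. Rings B and C then form together, after C2 and C3 have been set in an open chain.

## Logic of the disconnections

**39 from 38.** The three O–CH2Ar bonds (two aryl benzyl ethers, one naphthylmethyl alkyl ether) are cut last. All fall under neutral hydrogenolysis, so no acid or base meets the free phenols. The forward step must finish before the ring benzylic C–O bonds react; for that reason the only alkyl ether is naphthylmethyl, which cleaves faster than a benzyl alkyl ether.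

**38 from 36 (through 37).** O3′–C4′ and O7′–C8′, the two non-benzylic C–O bonds of the bicycle, are cut. Closing them by O-alkylation at primary carbons breaks no bond to a stereocentre and needs no acid. The bicycle becomes an open-chain tetraol. The forward step must sulfonylate the two primary hydroxyls in preference to the two benzylic ones.

**36 from 23 and 33 (through 34 and 35).** C1′–C2′ is cut as an aldol bond. This joins the two halves late and sets C1′ and C2′ by auxiliary control, which is required because C2/C3 are too far away to help. The syn relation of O3′ and C5′ along C2′–C1′–C8′ matches a boron syn-aldol. The forward step must override the resident C5′ centre of 33 and tolerate its silylene.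

**33 from 25 and 26 (through 27–32).** C5′–C6′ is cut as a second syn-aldol bond. The imide carbonyl becomes C4′, the allyl terminus is cleaved to the C8′ carboxyl, and a silylene ties the oxygens on C4′ and C6′ so that fluoride, not acid, can release them. 25 comes from 8 and 24. The demand is clean oxidative cleavage next to an electron-rich ring.

**23 from 20 (through 21 and 22).** These are functional-group changes only: the C7 phenol is methylated and the C5 silyloxymethyl group is unmasked and oxidised. The C5 carbon is carried as a silyl ether because a free alcohol or aldehyde would interfere with the alkoxide and gold steps.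

**20 from 19 (key).** C3a–C7a and C6–C7 are cut and the C7 oxygen is returned to a furan. One isomerisation replaces an arene synthesis with awkward oxygenation, and C2/C3 are untouched. The forward step needs an ethynyl ether on a benzylic, ionisable oxygen to survive long enough to cyclise.

**19 from 15 and 16 (through 17 and 18).** O1–C7a is cut; 16 supplies C7a and C7. The neighbouring primary oxygen must carry a group that cannot migrate to the alkoxide. That requirement, together with the final hydrogenolysis, fixes the naphthylmethyl ether of 15.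

**15 from 10 and 11 (through 12, 13 and 14).** C2–C3 is cut as an anti-aldol bond. The cis ring requires the anti (1S,2S) diad, so a magnesium-catalysed anti-aldol of the imide is used instead of a boron syn-aldol. The demand is anti selectivity without epimerising the acidic furyl-bearing carbon.

**10 from 7 and 8; 7 from 3 and 4 (through 5 and 6); 3 from 1 (through 2).** The furan C2–CH2 bond is cut as a cross-coupling. Lithiation or electrophilic substitution of a 3-substituted furan favours the wrong α-position, so the 2,4-pattern is bought as the bromine of 1.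

## Other disconnections considered

**Alternative 1:** The cut removes C5′–C6′ and C1′–C2′ together. In the forward step the lithium anion of dithiane A3 adds to the menthyloxybutenolide A2 anti to the menthyloxy group, and the lactone enolate is trapped by aldehyde A4 anti to the new substituent, to give A1.

- In favour: three components join in one flask. C1′ and C5′ are set with absolute control from a cheap, crystalline chiral acetal, with no auxiliary to attach and remove.
- Against: the C2′ carbinol is not controlled and C6′ arrives as a dithioketal. Dithiane removal next to electron-rich rings, a stereoselective ketone reduction, reduction of the lactone and acetal carbons and closure at both benzylic carbons remain. Those closures normally rely on acid and a thermodynamic exo preference, and acid threatens the cis C2–O1 bond.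
- Comparison: on structure it addresses only the bicycle; A4 is the silyl analogue of 23, so it would replace steps 14–24 and not step 10. On mechanism it is an anionic conjugate addition–aldol under substrate control, against two auxiliary-controlled boron aldols. It is the better plan in C–C bond economy and the equal in absolute control at C1′ and C5′. It is weaker at C2′ and C6′ and in post-processing, so the overall step count is expected to be similar.

**Alternative 2:** The cut is C2′–O3′. In the forward step base adds the C4′ hydroxyl of arylidene lactone A6 to the benzylidene carbon, and protonation at C1′ gives the bicyclic lactone A5.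

- In favour: it is base-mediated, so the C2–O1 bond is not exposed to acid. The addition is reversible, so the exo aryl group at C2′ should be favoured, and cis fusion is enforced by the ring. It avoids the selective sulfonylation of a tetraol, a point on which it is better than the chosen plan.
- Against: the closure is 5-endo-trig, and the acceptor carbon carries an electron-rich aryl group, so addition is slow and easily reversed. C8′ remains a carbonyl that must be reduced and the ring re-closed, which adds two or three steps.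
- Comparison: on structure it again covers only the bicycle. On mechanism it sets C2′ by equilibrium where the chosen plan uses a kinetic aldol. It is the equal in control of the ring fusion, and the step count is about the same.

**Alternative 3:** The cut is C1′–C5′ and C6′–O7′. In the forward step Cp2TiCl (trivalent titanium) opens the terminal epoxide of A8 to a radical at C1′, which cyclises 5-exo onto the alkene. Iodine then converts the benzylic C6′ position into an electrophile that the titanium alkoxide closes, to give A7.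

- In favour: both tetrahydrofuran rings form in one flask under neutral, non-acidic conditions that suit the cis C2–O1 bond and the silyl and benzyl ethers. No carbonyl redox adjustment is needed. It is clearly better in step economy: about four steps from an aldehyde, against eleven for steps 14–24.
- Against: C2′ must be set beforehand, which needs an asymmetric route to the epoxy alcohol on advanced material. C1′ and C5′ are set by a radical transition state and C6′ by an ionic closure, both under substrate control. Iodine meets electron-rich rings, and the cinnamyl-type ether can ionise.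
- Comparison: on structure it does nothing for ring B. On mechanism it is radical where the chosen plan is polar. It is superior in length and inferior in stereochemical certainty, so it is the natural replacement if the aldol sequence is judged too long.

Key step: step 10

Remark: the given stereodescriptors place the C2 aryl and C3 hydroxymethyl groups on the same face (2S,3S), so the open-chain precursor must be the anti (1S,2S) diad; ring B carries four substituents.

Remark: compared with a plain benzyl ether at the primary oxygen, the precursor carries naphthalen-2-ylmethyl (NAP) there. It cannot migrate under KH and leaves quickly in the last step. TBS = tert-butyldimethylsilyl; ArB = the (2S,3S)-2-(4-benzyloxy-3-methoxyphenyl)-7-methoxy-3-[(naphthalen-2-ylmethoxy)methyl]-2,3-dihydro-1-benzofuran-5-yl group.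

## Route

Step 1
Reactants: 1 5-bromofuran-3-carboxylic acid
Product: 2 (5-bromofuran-3-yl)methanol
Conditions: BH3·THF, THF, 0 °C to rt; MeOH quench
Reagents that add atoms: none
Why: Borane reduces the carboxylic acid chemoselectively (acyloxyborane reduction) and leaves the bromofuran intact; the bromine marks the future side-chain position.

Step 2
Reactants: 2 (5-bromofuran-3-yl)methanol
Product: 3 tert-butyl[(5-bromofuran-3-yl)methoxy]dimethylsilane
Conditions: TBSCl, imidazole, DMF, rt
Reagents that add atoms: tert-butyldimethylsilyl chloride, CC(C)(C)[Si](C)(C)Cl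
Why: Standard imidazole-promoted silylation of a primary alcohol; the TBS ether survives every base used up to the gold step and is the only silyl ether present when it is removed.

Step 3
Reactants: 3 tert-butyl[(5-bromofuran-3-yl)methoxy]dimethylsilane; 4 ethyl bromoacetate
Product: 6 ethyl 2-{4-[(tert-butyldimethylsilyloxy)methyl]furan-2-yl}acetate, via bromozinc ester enolate 5 (not isolated)
Conditions: Zn dust, TMSCl (cat.), THF, 40 °C; then 3, Pd2(dba)3 (1 mol %), XPhos (4 mol %), THF, 50 °C
Reagents that add atoms: zinc, [Zn] (present only in 5)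
Why: Zinc insertion gives the Reformatsky reagent, which undergoes Negishi-type coupling (α-arylation of a zinc ester enolate) with the 2-bromofuran on a zerovalent palladium/biarylphosphine catalyst. The bromine places the chain on the α-carbon remote from the silyloxymethyl group, so the 2,4-pattern needs no regioselective metalation.

Step 4
Reactants: 6 ethyl 2-{4-[(tert-butyldimethylsilyloxy)methyl]furan-2-yl}acetate
Product: 7 2-{4-[(tert-butyldimethylsilyloxy)methyl]furan-2-yl}acetic acid
Conditions: LiOH, THF/H2O, 0 °C to rt; then cold 0.5 M HCl to pH 4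
Reagents that add atoms: lithium hydroxide, [Li+].[OH-]
Why: Saponification of an unhindered ethyl ester; brief cold acidification to pH 4 leaves the primary TBS ether in place.

Step 5
Reactants: 7 2-{4-[(tert-butyldimethylsilyloxy)methyl]furan-2-yl}acetic acid; 8 (4S)-4-benzyl-1,3-oxazolidin-2-one
Product: 10 (4S)-4-benzyl-3-(2-{4-[(tert-butyldimethylsilyloxy)methyl]furan-2-yl}acetyl)-1,3-oxazolidin-2-one, via mixed pivalic anhydride 9 (not isolated)
Conditions: PivCl, Et3N, THF, −20 °C; then 8, LiCl, rt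
Reagents that add atoms: pivaloyl chloride, CC(C)(C)C(Cl)=O (present only in 9)
Why: Mixed-anhydride N-acylation of the oxazolidinone under LiCl/Et3N activation; the hindered pivaloyl carbonyl directs attack to the furylacetyl carbonyl and no strong base meets the acidic methylene.

Step 6
Reactants: 10 (4S)-4-benzyl-3-(2-{4-[(tert-butyldimethylsilyloxy)methyl]furan-2-yl}acetyl)-1,3-oxazolidin-2-one; 11 4-benzyloxy-3-methoxybenzaldehyde
Product: 13 (4S)-4-benzyl-3-[(2S,3S)-3-(4-benzyloxy-3-methoxyphenyl)-2-{4-[(tert-butyldimethylsilyloxy)methyl]furan-2-yl}-3-hydroxypropanoyl]-1,3-oxazolidin-2-one, via trimethylsilyl ether 12 (not isolated)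
Conditions: MgCl2 (20 mol %), Et3N, TMSCl, EtOAc, rt; then MeOH, PPTS (cat.), 0 °C
Reagents that add atoms: chlorotrimethylsilane, C[Si](C)(C)Cl (present only in 12)
Why: Magnesium-halide-catalysed direct anti-aldol of an N-acyloxazolidinone: the chelated (Z)-magnesium enolate is attacked through a boat transition state on the face opposite the auxiliary benzyl group, which should set the anti (2S,3S) diad. Silylation of the aldolate blocks retro-aldol and epimerisation of the acidic furyl-bearing carbon, and the aldehyde cannot enolise.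

Step 7
Reactants: 13 (4S)-4-benzyl-3-[(2S,3S)-3-(4-benzyloxy-3-methoxyphenyl)-2-{4-[(tert-butyldimethylsilyloxy)methyl]furan-2-yl}-3-hydroxypropanoyl]-1,3-oxazolidin-2-one
Product: 14 (1S,2S)-1-(4-benzyloxy-3-methoxyphenyl)-2-{4-[(tert-butyldimethylsilyloxy)methyl]furan-2-yl}propane-1,3-diol
Conditions: LiBH4, H2O (1 equiv), Et2O/THF, 0 °C
Reagents that add atoms: none
Why: Reductive cleavage of the imide by hydride attack at the exocyclic carbonyl releases the auxiliary for reuse and touches neither stereocentre; low temperature limits retro-aldol.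

Step 8
Reactants: 14 (1S,2S)-1-(4-benzyloxy-3-methoxyphenyl)-2-{4-[(tert-butyldimethylsilyloxy)methyl]furan-2-yl}propane-1,3-diol
Product: 15 (1S,2S)-1-(4-benzyloxy-3-methoxyphenyl)-2-{4-[(tert-butyldimethylsilyloxy)methyl]furan-2-yl}-3-(naphthalen-2-ylmethoxy)propan-1-ol
Conditions: Ag2O, 2-(bromomethyl)naphthalene, CH2Cl2, rt
Reagents that add atoms: 2-(bromomethyl)naphthalene, BrCc1ccc2ccccc2c1
Why: Silver-oxide-mediated mono-O-alkylation (Williamson type) of a 1,3-diol is selective for the unhindered primary hydroxyl. The NAP ether cannot migrate to the neighbouring alkoxide in step 9 and is hydrogenolysed faster than a benzyl alkyl ether.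

Step 9
Reactants: 15 (1S,2S)-1-(4-benzyloxy-3-methoxyphenyl)-2-{4-[(tert-butyldimethylsilyloxy)methyl]furan-2-yl}-3-(naphthalen-2-ylmethoxy)propan-1-ol; 16 trichloroethylene
Product: 19 (1S,2S)-1-(4-benzyloxy-3-methoxyphenyl)-1-(ethynyloxy)-2-{4-[(tert-butyldimethylsilyloxy)methyl]furan-2-yl}-3-(naphthalen-2-ylmethoxy)propane, via dichlorovinyl ether 17 (not isolated), via lithium alkoxyacetylide 18 (not isolated)
Conditions: KH, THF, 0 °C; 16, −50 to 0 °C; then n-BuLi (2.5 equiv), −78 °C; MeOH, −78 °C; cold neutral work-up, used at once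
Reagents that add atoms: n-butyllithium, [Li]CCCC (lithium present only in 18)
Why: The potassium alkoxide adds to dichloroacetylene formed in situ to give the (E)-1,2-dichlorovinyl ether; n-BuLi then removes HCl and exchanges the remaining chlorine to give the lithium alkoxyacetylide, which is protonated cold (dichlorovinyl ether route to alkynyl ethers). The C1–O bond is never broken, so C1 keeps its configuration.

Step 10
Reactants: 19 (1S,2S)-1-(4-benzyloxy-3-methoxyphenyl)-1-(ethynyloxy)-2-{4-[(tert-butyldimethylsilyloxy)methyl]furan-2-yl}-3-(naphthalen-2-ylmethoxy)propane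
Product: 20 (2S,3S)-2-(4-benzyloxy-3-methoxyphenyl)-5-[(tert-butyldimethylsilyloxy)methyl]-3-[(naphthalen-2-ylmethoxy)methyl]-2,3-dihydro-1-benzofuran-7-ol
Conditions: (Ph3P)AuNTf2 (3 mol %), 2,6-di-tert-butyl-4-methylpyridine (5 mol %), 4 Å MS, CH2Cl2, −20 to 0 °C
Reagents that add atoms: none
Why: Cationic monovalent gold binds the electron-rich alkyne of 19 and the furan C2=C3 bond attacks the oxygen-bearing alkyne carbon, so C3a–C7a forms and the dihydrofuran ring closes 5-exo-dig to a cyclopropyl gold carbene. Opening of the cyclopropane and the furan C–O bond gives a (Z)-dienone gold carbene whose carbene carbon (future C7) is captured by the carbonyl oxygen on C6; the resulting oxepine/arene oxide closes ring B as a six-membered carbocycle through the C6–C7 bond. The arene oxide opens at C6–O, because that cation is stabilised by O1 on C7a, and a hydrogen shift leaves the hydroxyl on C7. The closest known reaction type is the gold-catalysed furan–yne phenol synthesis with ynol-ether tethers, which gives 7-hydroxy-2,3-dihydrobenzofurans. No stereocentre is created; C2 and C3 are spectators, so the cis (2S,3S) relation of 20 is inherited from the anti diad of 19. The selectivity needed is regiochemical and is fixed by the substrate: the tether oxygen on the internal alkyne carbon puts O1 on C7a and OH on C7, and the 2,4-disubstituted furan puts the silyloxymethyl group on C5 and hydrogen on C4 and C6. Loss of the benzylic C2–O1 bond from the gold-activated ynol ether is held back by the low temperature, the hindered base that removes traces of acid, and the speed of the intramolecular furan attack.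

Step 11
Reactants: 20 (2S,3S)-2-(4-benzyloxy-3-methoxyphenyl)-5-[(tert-butyldimethylsilyloxy)methyl]-3-[(naphthalen-2-ylmethoxy)methyl]-2,3-dihydro-1-benzofuran-7-ol
Product: 21 tert-butyl{[(2S,3S)-2-(4-benzyloxy-3-methoxyphenyl)-7-methoxy-3-[(naphthalen-2-ylmethoxy)methyl]-2,3-dihydro-1-benzofuran-5-yl]methoxy}dimethylsilane
Conditions: MeI, K2CO3, acetone, rt
Reagents that add atoms: iodomethane, CI
Why: Williamson O-methylation of the only acidic hydroxyl; mild carbonate base does not disturb the cis C2/C3 pair.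

Step 12
Reactants: 21 tert-butyl{[(2S,3S)-2-(4-benzyloxy-3-methoxyphenyl)-7-methoxy-3-[(naphthalen-2-ylmethoxy)methyl]-2,3-dihydro-1-benzofuran-5-yl]methoxy}dimethylsilane
Product: 22 [(2S,3S)-2-(4-benzyloxy-3-methoxyphenyl)-7-methoxy-3-[(naphthalen-2-ylmethoxy)methyl]-2,3-dihydro-1-benzofuran-5-yl]methanol
Conditions: TBAF, THF, 0 °C
Reagents that add atoms: none
Why: Fluoride cleavage of the single silyl ether; benzyl and NAP ethers are inert.

Step 13
Reactants: 22 [(2S,3S)-2-(4-benzyloxy-3-methoxyphenyl)-7-methoxy-3-[(naphthalen-2-ylmethoxy)methyl]-2,3-dihydro-1-benzofuran-5-yl]methanol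
Product: 23 (2S,3S)-2-(4-benzyloxy-3-methoxyphenyl)-7-methoxy-3-[(naphthalen-2-ylmethoxy)methyl]-2,3-dihydro-1-benzofuran-5-carbaldehyde
Conditions: MnO2, CH2Cl2, rt
Reagents that add atoms: none
Why: Neutral, heterogeneous oxidation that is selective for the benzylic alcohol and stops at the aldehyde; no acid or base reaches C2.

Step 14
Reactants: 8 (4S)-4-benzyl-1,3-oxazolidin-2-one; 24 pent-4-enoyl chloride
Product: 25 (4S)-4-benzyl-3-(pent-4-enoyl)-1,3-oxazolidin-2-one
Conditions: n-BuLi, THF, −78 °C; then 24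
Reagents that add atoms: none
Why: N-acylation of the lithiated oxazolidinone with an acid chloride, the standard entry to aldol imides.

Step 15
Reactants: 25 (4S)-4-benzyl-3-(pent-4-enoyl)-1,3-oxazolidin-2-one; 26 4-benzyloxy-3,5-dimethoxybenzaldehyde
Product: 27 (4S)-4-benzyl-3-[(2S)-2-[(S)-(4-benzyloxy-3,5-dimethoxyphenyl)(hydroxy)methyl]pent-4-enoyl]-1,3-oxazolidin-2-one
Conditions: Bu2BOTf, iPr2NEt, CH2Cl2, −78 to 0 °C; then pH 7 buffer, MeOH, H2O2, 0 °C
Reagents that add atoms: none
Why: Evans syn-aldol: the (Z)-dibutylboron enolate reacts through a Zimmerman–Traxler chair with the auxiliary carbonyl turned away, which should set the future C5′ and C6′ as the (2S,3S) syn diad.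

Step 16
Reactants: 27 (4S)-4-benzyl-3-[(2S)-2-[(S)-(4-benzyloxy-3,5-dimethoxyphenyl)(hydroxy)methyl]pent-4-enoyl]-1,3-oxazolidin-2-one
Product: 28 (1S,2R)-1-(4-benzyloxy-3,5-dimethoxyphenyl)-2-(prop-2-en-1-yl)propane-1,3-diol
Conditions: LiBH4, H2O (1 equiv), Et2O, 0 °C
Reagents that add atoms: none
Why: Reductive removal of the auxiliary as in step 7; the imide carbonyl becomes C4′.

Step 17
Reactants: 28 (1S,2R)-1-(4-benzyloxy-3,5-dimethoxyphenyl)-2-(prop-2-en-1-yl)propane-1,3-diol
Product: 29 (4S,5R)-4-(4-benzyloxy-3,5-dimethoxyphenyl)-2,2-di-tert-butyl-5-(prop-2-en-1-yl)-1,3,2-dioxasilinane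
Conditions: t-Bu2Si(OTf)2, 2,6-lutidine, CH2Cl2, 0 °C
Reagents that add atoms: di-tert-butylsilyl bis(trifluoromethanesulfonate), CC(C)(C)[Si](OS(=O)(=O)C(F)(F)F)(OS(=O)(=O)C(F)(F)F)C(C)(C)C
Why: Silylene protection of the 1,3-diol; it tolerates the oxidations and the boron aldol and is later removed by fluoride, so the late intermediate never meets acid.

Step 18
Reactants: 29 (4S,5R)-4-(4-benzyloxy-3,5-dimethoxyphenyl)-2,2-di-tert-butyl-5-(prop-2-en-1-yl)-1,3,2-dioxasilinane
Product: 30 2-[(4S,5R)-4-(4-benzyloxy-3,5-dimethoxyphenyl)-2,2-di-tert-butyl-1,3,2-dioxasilinan-5-yl]acetaldehyde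
Conditions: OsO4 (2 mol %), NaIO4, 2,6-lutidine, dioxane/H2O, rt
Reagents that add atoms: osmium tetroxide, O=[Os](=O)(=O)=O; sodium periodate, [Na+].[O-]I(=O)(=O)=O
Why: Lemieux–Johnson cleavage (dihydroxylation then periodate cleavage) of the terminal alkene; OsO4 does not attack the electron-rich arene, which rules out ozone or RuO4.

Step 19
Reactants: 30 2-[(4S,5R)-4-(4-benzyloxy-3,5-dimethoxyphenyl)-2,2-di-tert-butyl-1,3,2-dioxasilinan-5-yl]acetaldehyde
Product: 31 2-[(4S,5R)-4-(4-benzyloxy-3,5-dimethoxyphenyl)-2,2-di-tert-butyl-1,3,2-dioxasilinan-5-yl]acetic acid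
Conditions: NaClO2, NaH2PO4, 2-methylbut-2-ene, t-BuOH/H2O, rt
Reagents that add atoms: sodium chlorite, [Na+].[O-]Cl=O
Why: Pinnick oxidation; the alkene scavenger removes hypochlorous acid before it can chlorinate the trialkoxyarene.

Step 20
Reactants: 31 2-[(4S,5R)-4-(4-benzyloxy-3,5-dimethoxyphenyl)-2,2-di-tert-butyl-1,3,2-dioxasilinan-5-yl]acetic acid; 8 (4S)-4-benzyl-1,3-oxazolidin-2-one
Product: 33 (4S)-4-benzyl-3-{2-[(4S,5R)-4-(4-benzyloxy-3,5-dimethoxyphenyl)-2,2-di-tert-butyl-1,3,2-dioxasilinan-5-yl]acetyl}-1,3-oxazolidin-2-one, via mixed pivalic anhydride 32 (not isolated)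
Conditions: PivCl, Et3N, THF, −20 °C; then 8, LiCl, rt
Reagents that add atoms: pivaloyl chloride, CC(C)(C)C(Cl)=O (present only in 32)
Why: Mixed-anhydride N-acylation as in step 5; the carboxyl carbon becomes C8′.

Step 21
Reactants: 23 (2S,3S)-2-(4-benzyloxy-3-methoxyphenyl)-7-methoxy-3-[(naphthalen-2-ylmethoxy)methyl]-2,3-dihydro-1-benzofuran-5-carbaldehyde; 33 (4S)-4-benzyl-3-{2-[(4S,5R)-4-(4-benzyloxy-3,5-dimethoxyphenyl)-2,2-di-tert-butyl-1,3,2-dioxasilinan-5-yl]acetyl}-1,3-oxazolidin-2-one
Product: 34 (4S)-4-benzyl-3-[(2S,3S)-3-(ArB)-2-[(4S,5R)-4-(4-benzyloxy-3,5-dimethoxyphenyl)-2,2-di-tert-butyl-1,3,2-dioxasilinan-5-yl]-3-hydroxypropanoyl]-1,3-oxazolidin-2-one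
Conditions: 33 (1.3 equiv), Bu2BOTf, iPr2NEt, CH2Cl2, −78 °C; then 23, −78 to 0 °C; pH 7 buffer, MeOH, H2O2, 0 °C
Reagents that add atoms: none
Why: Second Evans syn-aldol: the auxiliary on the boron (Z)-enolate dominates over the resident C5′ centre and should set C1′ and C2′ as the (2S,3S) syn diad. The remote C2/C3 pair has no influence, so reagent control is essential.

Step 22
Reactants: 34 (4S)-4-benzyl-3-[(2S,3S)-3-(ArB)-2-[(4S,5R)-4-(4-benzyloxy-3,5-dimethoxyphenyl)-2,2-di-tert-butyl-1,3,2-dioxasilinan-5-yl]-3-hydroxypropanoyl]-1,3-oxazolidin-2-one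
Product: 35 (1S,2R)-1-(ArB)-2-[(4S,5R)-4-(4-benzyloxy-3,5-dimethoxyphenyl)-2,2-di-tert-butyl-1,3,2-dioxasilinan-5-yl]propane-1,3-diol
Conditions: LiBH4, H2O (1 equiv), Et2O/THF, 0 °C
Reagents that add atoms: none
Why: Reductive removal of the auxiliary turns the imide carbonyl into the C8′ hydroxymethyl group without touching any stereocentre.

Step 23
Reactants: 35 (1S,2R)-1-(ArB)-2-[(4S,5R)-4-(4-benzyloxy-3,5-dimethoxyphenyl)-2,2-di-tert-butyl-1,3,2-dioxasilinan-5-yl]propane-1,3-diol
Product: 36 (1S,2R,3R,4S)-1-(4-benzyloxy-3,5-dimethoxyphenyl)-4-(ArB)-2,3-bis(hydroxymethyl)butane-1,4-diol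
Conditions: TBAF, AcOH, THF, 0 °C to rt
Reagents that add atoms: none
Why: Buffered fluoride removes the silylene and frees the C4′ and C6′ hydroxyls; no acid reaches the benzylic carbinols or the C2–O1 bond.

Step 24
Reactants: 36 (1S,2R,3R,4S)-1-(4-benzyloxy-3,5-dimethoxyphenyl)-4-(ArB)-2,3-bis(hydroxymethyl)butane-1,4-diol
Product: 38 (1′R,2′S,5′R,6′S)-2′-(ArB)-6′-(4-benzyloxy-3,5-dimethoxyphenyl)-3′,7′-dioxabicyclo[3.3.0]octane, via bis(methanesulfonate) 37 (not isolated)
Conditions: MsCl (2.2 equiv), pyridine, −20 °C to rt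
Reagents that add atoms: methanesulfonyl chloride, CS(Cl)(=O)=O (present only in 37)
Why: Primary-selective mesylation followed by double intramolecular Williamson etherification (5-exo-tet): each benzylic hydroxyl displaces the primary mesylate four atoms away, forming O3′–C4′ and O7′–C8′. No bond to a stereocentre is broken, so cis fusion follows from C1′/C5′ and the exo aryl groups from C2′/C6′.

Step 25
Reactants: 38 (1′R,2′S,5′R,6′S)-2′-(ArB)-6′-(4-benzyloxy-3,5-dimethoxyphenyl)-3′,7′-dioxabicyclo[3.3.0]octane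
Product: 39 4-[(1S,3aR,4S,6aR)-4-[(2S,3S)-2-(4-hydroxy-3-methoxyphenyl)-3-(hydroxymethyl)-7-methoxy-2,3-dihydro-1-benzofuran-5-yl]tetrahydro-1H,3H-furo[3,4-c]furan-1-yl]-2,6-dimethoxyphenol
Conditions: H2 (1 atm), 10% Pd/C, EtOAc/EtOH, rt; stopped as soon as 38 is consumed
Reagents that add atoms: none
Why: Hydrogenolysis of two aryl benzyl ethers and one NAP ether, all fast-cleaving arylmethyl ethers, under neutral conditions; a short reaction should spare the slower ring benzylic C–O bonds.

## Compound list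

1 | 5-bromofuran-3-carboxylic acid | OC(=O)c1coc(Br)c1 | starting material
2 | (5-bromofuran-3-yl)methanol | OCc1coc(Br)c1 | intermediate
3 | tert-butyl[(5-bromofuran-3-yl)methoxy]dimethylsilane | CC(C)(C)[Si](C)(C)OCc1coc(Br)c1 | intermediate
4 | ethyl bromoacetate | CCOC(=O)CBr | starting material
5 | (2-ethoxy-2-oxoethyl)zinc bromide | CCOC(=O)C[Zn]Br | intermediate
6 | ethyl 2-{4-[(tert-butyldimethylsilyloxy)methyl]furan-2-yl}acetate | CCOC(=O)Cc1cc(CO[Si](C)(C)C(C)(C)C)co1 | intermediate
7 | 2-{4-[(tert-butyldimethylsilyloxy)methyl]furan-2-yl}acetic acid | OC(=O)Cc1cc(CO[Si](C)(C)C(C)(C)C)co1 | intermediate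
8 | (4S)-4-benzyl-1,3-oxazolidin-2-one | O=C1N[C@@H](Cc2ccccc2)CO1 | starting material
9 | 2-{4-[(tert-butyldimethylsilyloxy)methyl]furan-2-yl}acetic pivalic anhydride | CC(C)(C)C(=O)OC(=O)Cc1cc(CO[Si](C)(C)C(C)(C)C)co1 | intermediate
10 | (4S)-4-benzyl-3-(2-{4-[(tert-butyldimethylsilyloxy)methyl]furan-2-yl}acetyl)-1,3-oxazolidin-2-one | O=C(Cc1cc(CO[Si](C)(C)C(C)(C)C)co1)N1[C@@H](Cc2ccccc2)COC1=O | intermediate
11 | 4-benzyloxy-3-methoxybenzaldehyde | COc1cc(C=O)ccc1OCc1ccccc1 | starting material
12 | O-trimethylsilyl ether of 13 | COc1cc([C@@H](O[Si](C)(C)C)[C@H](C(=O)N2[C@@H](Cc3ccccc3)COC2=O)c2cc(CO[Si](C)(C)C(C)(C)C)co2)ccc1OCc1ccccc1 | intermediate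
13 | (4S)-4-benzyl-3-[(2S,3S)-3-(4-benzyloxy-3-methoxyphenyl)-2-{4-[(tert-butyldimethylsilyloxy)methyl]furan-2-yl}-3-hydroxypropanoyl]-1,3-oxazolidin-2-one | COc1cc([C@@H](O)[C@H](C(=O)N2[C@@H](Cc3ccccc3)COC2=O)c2cc(CO[Si](C)(C)C(C)(C)C)co2)ccc1OCc1ccccc1 | intermediate
14 | (1S,2S)-1-(4-benzyloxy-3-methoxyphenyl)-2-{4-[(tert-butyldimethylsilyloxy)methyl]furan-2-yl}propane-1,3-diol | COc1cc([C@@H](O)[C@H](CO)c2cc(CO[Si](C)(C)C(C)(C)C)co2)ccc1OCc1ccccc1 | intermediate
15 | (1S,2S)-1-(4-benzyloxy-3-methoxyphenyl)-2-{4-[(tert-butyldimethylsilyloxy)methyl]furan-2-yl}-3-(naphthalen-2-ylmethoxy)propan-1-ol | COc1cc([C@@H](O)[C@H](COCc2ccc3ccccc3c2)c2cc(CO[Si](C)(C)C(C)(C)C)co2)ccc1OCc1ccccc1 | intermediate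
16 | trichloroethylene | ClC=C(Cl)Cl | starting material
17 | (E)-1,2-dichlorovinyl ether of 15 | COc1cc([C@@H](O/C(Cl)=C\Cl)[C@H](COCc2ccc3ccccc3c2)c2cc(CO[Si](C)(C)C(C)(C)C)co2)ccc1OCc1ccccc1 | intermediate
18 | lithium acetylide of 19 (lithium on the terminal alkyne carbon) | COc1cc([C@@H](OC#C[Li])[C@H](COCc2ccc3ccccc3c2)c2cc(CO[Si](C)(C)C(C)(C)C)co2)ccc1OCc1ccccc1 | intermediate
19 | (1S,2S)-1-(4-benzyloxy-3-methoxyphenyl)-1-(ethynyloxy)-2-{4-[(tert-butyldimethylsilyloxy)methyl]furan-2-yl}-3-(naphthalen-2-ylmethoxy)propane | COc1cc([C@@H](OC#C)[C@H](COCc2ccc3ccccc3c2)c2cc(CO[Si](C)(C)C(C)(C)C)co2)ccc1OCc1ccccc1 | intermediate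
20 | (2S,3S)-2-(4-benzyloxy-3-methoxyphenyl)-5-[(tert-butyldimethylsilyloxy)methyl]-3-[(naphthalen-2-ylmethoxy)methyl]-2,3-dihydro-1-benzofuran-7-ol (cis) | COc1cc([C@H]2Oc3c(O)cc(CO[Si](C)(C)C(C)(C)C)cc3[C@H]2COCc2ccc3ccccc3c2)ccc1OCc1ccccc1 | intermediate
21 | 7-O-methyl ether of 20 | COc1cc([C@H]2Oc3c(OC)cc(CO[Si](C)(C)C(C)(C)C)cc3[C@H]2COCc2ccc3ccccc3c2)ccc1OCc1ccccc1 | intermediate
22 | [(2S,3S)-2-(4-benzyloxy-3-methoxyphenyl)-7-methoxy-3-[(naphthalen-2-ylmethoxy)methyl]-2,3-dihydro-1-benzofuran-5-yl]methanol | COc1cc([C@H]2Oc3c(OC)cc(CO)cc3[C@H]2COCc2ccc3ccccc3c2)ccc1OCc1ccccc1 | intermediate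
23 | (2S,3S)-2-(4-benzyloxy-3-methoxyphenyl)-7-methoxy-3-[(naphthalen-2-ylmethoxy)methyl]-2,3-dihydro-1-benzofuran-5-carbaldehyde | COc1cc([C@H]2Oc3c(OC)cc(C=O)cc3[C@H]2COCc2ccc3ccccc3c2)ccc1OCc1ccccc1 | intermediate
24 | pent-4-enoyl chloride | C=CCCC(Cl)=O | starting material
25 | (4S)-4-benzyl-3-(pent-4-enoyl)-1,3-oxazolidin-2-one | C=CCCC(=O)N1[C@@H](Cc2ccccc2)COC1=O | intermediate
26 | 4-benzyloxy-3,5-dimethoxybenzaldehyde | COc1cc(C=O)cc(OC)c1OCc1ccccc1 | starting material
27 | (4S)-4-benzyl-3-[(2S)-2-[(S)-(4-benzyloxy-3,5-dimethoxyphenyl)(hydroxy)methyl]pent-4-enoyl]-1,3-oxazolidin-2-one | C=CC[C@H](C(=O)N1[C@@H](Cc2ccccc2)COC1=O)[C@H](O)c1cc(OC)c(OCc2ccccc2)c(OC)c1 | intermediate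
28 | (1S,2R)-1-(4-benzyloxy-3,5-dimethoxyphenyl)-2-(prop-2-en-1-yl)propane-1,3-diol | C=CC[C@H](CO)[C@H](O)c1cc(OC)c(OCc2ccccc2)c(OC)c1 | intermediate
29 | (4S,5R)-4-(4-benzyloxy-3,5-dimethoxyphenyl)-2,2-di-tert-butyl-5-(prop-2-en-1-yl)-1,3,2-dioxasilinane | C=CC[C@@H]1CO[Si](C(C)(C)C)(C(C)(C)C)O[C@@H]1c1cc(OC)c(OCc2ccccc2)c(OC)c1 | intermediate
30 | 2-[(4S,5R)-4-(4-benzyloxy-3,5-dimethoxyphenyl)-2,2-di-tert-butyl-1,3,2-dioxasilinan-5-yl]acetaldehyde | O=CC[C@@H]1CO[Si](C(C)(C)C)(C(C)(C)C)O[C@@H]1c1cc(OC)c(OCc2ccccc2)c(OC)c1 | intermediate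
31 | 2-[(4S,5R)-4-(4-benzyloxy-3,5-dimethoxyphenyl)-2,2-di-tert-butyl-1,3,2-dioxasilinan-5-yl]acetic acid | OC(=O)C[C@@H]1CO[Si](C(C)(C)C)(C(C)(C)C)O[C@@H]1c1cc(OC)c(OCc2ccccc2)c(OC)c1 | intermediate
32 | mixed pivalic anhydride of 31 | CC(C)(C)C(=O)OC(=O)C[C@@H]1CO[Si](C(C)(C)C)(C(C)(C)C)O[C@@H]1c1cc(OC)c(OCc2ccccc2)c(OC)c1 | intermediate
33 | (4S)-4-benzyl-3-{2-[(4S,5R)-4-(4-benzyloxy-3,5-dimethoxyphenyl)-2,2-di-tert-butyl-1,3,2-dioxasilinan-5-yl]acetyl}-1,3-oxazolidin-2-one | O=C(C[C@@H]1CO[Si](C(C)(C)C)(C(C)(C)C)O[C@@H]1c1cc(OC)c(OCc2ccccc2)c(OC)c1)N1[C@@H](Cc2ccccc2)COC1=O | intermediate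
34 | (4S)-4-benzyl-3-[(2S,3S)-3-(ArB)-2-[(4S,5R)-4-(4-benzyloxy-3,5-dimethoxyphenyl)-2,2-di-tert-butyl-1,3,2-dioxasilinan-5-yl]-3-hydroxypropanoyl]-1,3-oxazolidin-2-one | COc1cc([C@H]2Oc3c(OC)cc([C@@H](O)[C@@H](C(=O)N4[C@@H](Cc5ccccc5)COC4=O)[C@@H]4CO[Si](C(C)(C)C)(C(C)(C)C)O[C@@H]4c4cc(OC)c(OCc5ccccc5)c(OC)c4)cc3[C@H]2COCc2ccc3ccccc3c2)ccc1OCc1ccccc1 | intermediate
35 | (1S,2R)-1-(ArB)-2-[(4S,5R)-4-(4-benzyloxy-3,5-dimethoxyphenyl)-2,2-di-tert-butyl-1,3,2-dioxasilinan-5-yl]propane-1,3-diol | COc1cc([C@H]2Oc3c(OC)cc([C@@H](O)[C@@H](CO)[C@@H]4CO[Si](C(C)(C)C)(C(C)(C)C)O[C@@H]4c4cc(OC)c(OCc5ccccc5)c(OC)c4)cc3[C@H]2COCc2ccc3ccccc3c2)ccc1OCc1ccccc1 | intermediate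
36 | (1S,2R,3R,4S)-1-(4-benzyloxy-3,5-dimethoxyphenyl)-4-(ArB)-2,3-bis(hydroxymethyl)butane-1,4-diol | COc1cc([C@H]2Oc3c(OC)cc([C@@H](O)[C@@H](CO)[C@H](CO)[C@H](O)c4cc(OC)c(OCc5ccccc5)c(OC)c4)cc3[C@H]2COCc2ccc3ccccc3c2)ccc1OCc1ccccc1 | intermediate
37 | bis(methanesulfonate) of 36 at the two primary hydroxyls | COc1cc([C@H]2Oc3c(OC)cc([C@@H](O)[C@@H](COS(C)(=O)=O)[C@H](COS(C)(=O)=O)[C@H](O)c4cc(OC)c(OCc5ccccc5)c(OC)c4)cc3[C@H]2COCc2ccc3ccccc3c2)ccc1OCc1ccccc1 | intermediate
38 | (1′R,2′S,5′R,6′S)-2′-(ArB)-6′-(4-benzyloxy-3,5-dimethoxyphenyl)-3′,7′-dioxabicyclo[3.3.0]octane (target as bis-O-benzyl, O-NAP ether) | COc1cc([C@H]2Oc3c(OC)cc([C@H]4OC[C@H]5[C@@H]4CO[C@@H]5c4cc(OC)c(OCc5ccccc5)c(OC)c4)cc3[C@H]2COCc2ccc3ccccc3c2)ccc1OCc1ccccc1 | intermediate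
39 | 4-[(1S,3aR,4S,6aR)-4-[(2S,3S)-2-(4-hydroxy-3-methoxyphenyl)-3-(hydroxymethyl)-7-methoxy-2,3-dihydro-1-benzofuran-5-yl]tetrahydro-1H,3H-furo[3,4-c]furan-1-yl]-2,6-dimethoxyphenol | COc1cc([C@H]2Oc3c(OC)cc([C@H]4OC[C@H]5[C@@H]4CO[C@@H]5c4cc(OC)c(O)c(OC)c4)cc3[C@H]2CO)ccc1O | target

## Step count and least certain steps

Total: 25 steps. Longest linear sequence: 18 steps (steps 1–13 and 21–25, from 1 to 39); the side branch from 8 and 24 to 33 is 7 steps.

**Step 10 (key step).** The most likely failure is heterolysis of the benzylic C2–O1 bond in the gold-activated ynol ether before the furan attacks, because the para-benzyloxy aryl group stabilises the cation; this would lose material or scramble C2. Adventitious water could also hydrate the ynol ether.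

Fallback: make ring B from an arene and form the cis ring by carbenoid C–H insertion.
- Setting out from 11, NaBH4 gives [4-(benzyloxy)-3-methoxyphenyl]methanol F1.
- Mitsunobu etherification of F1 with commercial methyl 3-bromo-4-hydroxy-5-methoxybenzoate gives the aryl benzyl ether F2.
- Palladium/XPhos coupling of F2 with the zinc enolate 5 gives the arylacetate F3.
- Diazo transfer (p-acetamidobenzenesulfonyl azide, DBU) gives the aryldiazoacetate F4.
- The dirhodium tetracarboxylate Rh2(R-PTTL)4, or its enantiomer, whichever delivers the required series, should insert the carbenoid into the benzylic ether C–H bond to give the cis diester F5.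
- DIBAL-H at −78 °C gives the diol F6, and MnO2 oxidises only the benzylic alcohol to the hydroxy aldehyde F7.
- Ag2O and 2-(bromomethyl)naphthalene then return the route at 23.

**Step 9.** The most likely failure is incomplete addition of the hindered secondary alkoxide to dichloroacetylene, or attack of the excess base on the NAP ether or the furan.

Fallback: build the alkyne by one-carbon olefination. Setting out from 15, acetic formic anhydride/pyridine gives the formate F8. CBr4/PPh3 converts F8 into the 2,2-dibromovinyl ether F9. Two equivalents of n-BuLi at −78 °C then give 18, which is protonated to return at 19.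

**Step 6.** The most likely failure is erosion of anti selectivity, or epimerisation at the furyl-bearing carbon, because this imide is much more acidic than a propionyl imide.

Fallback: change the auxiliary class and the enolate topology. Setting out from 7, coupling with (4R)-4-benzyl-1,3-thiazolidine-2-thione (EDC, DMAP) gives the N-acylthiazolidinethione F10. Its MgBr2·OEt2-catalysed aldol with 11 (Et3N, TMSCl) goes through a non-chelated enolate, on the opposite enolate face to the oxazolidinone, so the (R)-auxiliary is the one expected to give the same (2S,3S) diad in adduct F11. This assignment is to be confirmed by correlation. NaBH4 cleaves F11 and returns the route at 14.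

**Step 24.** The most likely failure is sulfonylation of the electron-rich benzylic hydroxyls. Ionisation there would give endo-aryl epimers at C2′ or C6′.

Fallback: close the rings one at a time. Setting out from 35, TsCl/Et3N with catalytic Me3N·HCl tosylates only the primary hydroxyl to give F12. TBAF removes the silylene, and the freed C6′ alkoxide closes ring E in the same flask to give the tetrahydrofuran diol F13. A Mitsunobu cyclodehydration (PPh3, DIAD) activates the primary hydroxyl of F13 and lets the C2′ hydroxyl close ring D with retention, returning at 38.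

## Further compounds

F1 | step 10 | [4-(benzyloxy)-3-methoxyphenyl]methanol | COc1cc(CO)ccc1OCc1ccccc1
F2 | step 10 | methyl 4-[(4-benzyloxy-3-methoxyphenyl)methoxy]-3-bromo-5-methoxybenzoate | COC(=O)c1cc(Br)c(OCc2ccc(OCc3ccccc3)c(OC)c2)c(OC)c1
F3 | step 10 | methyl 4-[(4-benzyloxy-3-methoxyphenyl)methoxy]-3-(2-ethoxy-2-oxoethyl)-5-methoxybenzoate | CCOC(=O)Cc1cc(C(=O)OC)cc(OC)c1OCc1ccc(OCc2ccccc2)c(OC)c1
F4 | step 10 | methyl 4-[(4-benzyloxy-3-methoxyphenyl)methoxy]-3-(1-diazo-2-ethoxy-2-oxoethyl)-5-methoxybenzoate | CCOC(=O)C(=[N+]=[N-])c1cc(C(=O)OC)cc(OC)c1OCc1ccc(OCc2ccccc2)c(OC)c1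
F5 | step 10 | 3-ethyl 5-methyl (2S,3R)-2-(4-benzyloxy-3-methoxyphenyl)-7-methoxy-2,3-dihydro-1-benzofuran-3,5-dicarboxylate (cis) | COc1cc([C@H]2Oc3c(OC)cc(C(=O)OC)cc3[C@H]2C(=O)OCC)ccc1OCc1ccccc1
F6 | step 10 | [(2S,3S)-2-(4-benzyloxy-3-methoxyphenyl)-3-(hydroxymethyl)-7-methoxy-2,3-dihydro-1-benzofuran-5-yl]methanol | COc1cc([C@H]2Oc3c(OC)cc(CO)cc3[C@H]2CO)ccc1OCc1ccccc1
F7 | step 10 | (2S,3S)-2-(4-benzyloxy-3-methoxyphenyl)-3-(hydroxymethyl)-7-methoxy-2,3-dihydro-1-benzofuran-5-carbaldehyde | COc1cc([C@H]2Oc3c(OC)cc(C=O)cc3[C@H]2CO)ccc1OCc1ccccc1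
F8 | step 9 | formate ester of 15 | COc1cc([C@@H](OC=O)[C@H](COCc2ccc3ccccc3c2)c2cc(CO[Si](C)(C)C(C)(C)C)co2)ccc1OCc1ccccc1
F9 | step 9 | 2,2-dibromovinyl ether of 15 | COc1cc([C@@H](OC=C(Br)Br)[C@H](COCc2ccc3ccccc3c2)c2cc(CO[Si](C)(C)C(C)(C)C)co2)ccc1OCc1ccccc1
F10 | step 6 | 1-[(4R)-4-benzyl-2-thioxo-1,3-thiazolidin-3-yl]-2-{4-[(tert-butyldimethylsilyloxy)methyl]furan-2-yl}ethan-1-one | O=C(Cc1cc(CO[Si](C)(C)C(C)(C)C)co1)N1[C@H](Cc2ccccc2)CSC1=S
F11 | step 6 | (2S,3S)-1-[(4R)-4-benzyl-2-thioxo-1,3-thiazolidin-3-yl]-3-(4-benzyloxy-3-methoxyphenyl)-2-{4-[(tert-butyldimethylsilyloxy)methyl]furan-2-yl}-3-hydroxypropan-1-one | COc1cc([C@@H](O)[C@H](C(=O)N2[C@H](Cc3ccccc3)CSC2=S)c2cc(CO[Si](C)(C)C(C)(C)C)co2)ccc1OCc1ccccc1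
F12 | step 24 | primary p-toluenesulfonate of 35 | COc1cc([C@H]2Oc3c(OC)cc([C@@H](O)[C@@H](COS(=O)(=O)c4ccc(C)cc4)[C@@H]4CO[Si](C(C)(C)C)(C(C)(C)C)O[C@@H]4c4cc(OC)c(OCc5ccccc5)c(OC)c4)cc3[C@H]2COCc2ccc3ccccc3c2)ccc1OCc1ccccc1
F13 | step 24 | (S)-(ArB)[(3R,4R,5S)-5-(4-benzyloxy-3,5-dimethoxyphenyl)-4-(hydroxymethyl)tetrahydrofuran-3-yl]methanol | COc1cc([C@H]2Oc3c(OC)cc([C@@H](O)[C@H]4CO[C@H](c5cc(OC)c(OCc6ccccc6)c(OC)c5)[C@H]4CO)cc3[C@H]2COCc2ccc3ccccc3c2)ccc1OCc1ccccc1
A1 | alternative 1 | trans,trans-3-[aryl(hydroxy)methyl]-4-[2-(4-benzyloxy-3,5-dimethoxyphenyl)-1,3-dithian-2-yl]-5-(l-menthyloxy)butyrolactone, carbinol carbon unassigned | COc1cc([C@H]2Oc3c(OC)cc(C(O)[C@H]4C(=O)O[C@@H](O[C@@H]5C[C@H](C)CC[C@H]5C(C)C)[C@@H]4C4(c5cc(OC)c(OCc6ccccc6)c(OC)c5)SCCCS4)cc3[C@H]2CO[Si](C)(C)C(C)(C)C)ccc1OCc1ccccc1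
A2 | alternative 1 | (5R)-5-[(1R,2S,5R)-menthyloxy]furan-2(5H)-one | O=C1C=C[C@H](O[C@@H]2C[C@H](C)CC[C@H]2C(C)C)O1
A3 | alternative 1 | 2-(4-benzyloxy-3,5-dimethoxyphenyl)-1,3-dithiane | COc1cc(C2SCCCS2)cc(OC)c1OCc1ccccc1
A4 | alternative 1 | (2S,3S)-2-(4-benzyloxy-3-methoxyphenyl)-3-[(tert-butyldimethylsilyloxy)methyl]-7-methoxy-2,3-dihydro-1-benzofuran-5-carbaldehyde | COc1cc([C@H]2Oc3c(OC)cc(C=O)cc3[C@H]2CO[Si](C)(C)C(C)(C)C)ccc1OCc1ccccc1
A5 | alternative 2 | exo,exo-2,6-diaryl-3,7-dioxabicyclo[3.3.0]octan-8-one (tris-O-benzyl series) | COc1cc([C@H]2Oc3c(OC)cc([C@H]4OC[C@H]5[C@@H]4C(=O)O[C@@H]5c4cc(OC)c(OCc5ccccc5)c(OC)c4)cc3[C@H]2COCc2ccccc2)ccc1OCc1ccccc1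
A6 | alternative 2 | (E)-α-arylidene-γ-(4-benzyloxy-3,5-dimethoxyphenyl)-β-(hydroxymethyl)-γ-butyrolactone, β,γ-trans | COc1cc([C@H]2Oc3c(OC)cc(/C=C4/C(=O)O[C@H](c5cc(OC)c(OCc6ccccc6)c(OC)c5)[C@H]4CO)cc3[C@H]2COCc2ccccc2)ccc1OCc1ccccc1
A7 | alternative 3 | target as bis(O-benzyl) phenol ether and primary TBS ether | COc1cc([C@H]2Oc3c(OC)cc([C@H]4OC[C@H]5[C@@H]4CO[C@@H]5c4cc(OC)c(OCc5ccccc5)c(OC)c4)cc3[C@H]2CO[Si](C)(C)C(C)(C)C)ccc1OCc1ccccc1
A8 | alternative 3 | (E)-3-(4-benzyloxy-3,5-dimethoxyphenyl)allyl ether of the aryl(oxiranyl)methanol, epoxide carbon unassigned because it becomes the radical centre | COc1cc([C@H]2Oc3c(OC)cc([C@@H](OC/C=C/c4cc(OC)c(OCc5ccccc5)c(OC)c4)C4CO4)cc3[C@H]2CO[Si](C)(C)C(C)(C)C)ccc1OCc1ccccc1
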